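The target is cut across ring B at C9–C10 and C11–C6 (spiro[5.5]undecane numbering), which removes the two-carbon unit C10–C11 with its isopropyl group as isoprene. The key step, an enantioselective palladium-catalysed Heck/Tsuji–Trost carboannulation, joins an alkenyl iodide (C9) to the diene and lets the resulting allyl complex be captured by C6, the acidic carbon between the two ring-A carbonyls. It closes ring B and sets both stereocentres in one operation. The precursor is the enolizable ring-A dione carrying a (Z)-3-iodoallyl side chain on that carbon. Ring A comes from 2,4,6-trihydroxybenzoic acid by dearomatizing C-methylation; hydrogenation of the isopropenyl group finishes the synthesis.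

Key step: step 8

Remark on numbering: in the spiro compounds ring A is C1–C5 (C1 = carbonyl next to C–Me, C3 = C–OMe, C4 = CMe2, C5 = carbonyl), C6 is the spiro carbon and ring B is C7–C11 (C8=C9 alkene, C11 bears the isopropyl group).

Remark on the chemistry: the sense of induction of the chiral ligand in step 8 cannot be predicted with certainty; the (S)-ligand is written, and its antipode is to be used if a first run shows the opposite sense.

Step 1
Reactants: 1 2,4,6-trihydroxybenzoic acid
Product: 2 benzyl 2,4,6-trihydroxybenzoate
Conditions: BnBr, KHCO3, DMF, rt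
Reagents that add atoms: benzyl bromide, BrCc1ccccc1
Why: Bicarbonate ionizes only the carboxylic acid, so SN2 O-benzylation of the carboxylate should give the ester and leave the three phenols free.

Step 2
Reactants: 2 benzyl 2,4,6-trihydroxybenzoate
Product: 3 benzyl 2,6-dihydroxy-4-methoxybenzoate
Conditions: MeI (1.05 equiv), K2CO3, acetone, rt
Reagents that add atoms: methyl iodide, CI
Why: The para hydroxyl is the most acidic and the only one not hydrogen-bonded to the ester, so Williamson etherification with one equivalent of methyl iodide should occur there.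

Step 3
Reactants: 3 benzyl 2,6-dihydroxy-4-methoxybenzoate
Product: 4 benzyl 2-hydroxy-4-methoxy-3,5,5-trimethyl-6-oxocyclohexa-1,3-diene-1-carboxylate
Conditions: MeI (6 equiv), NaOMe (5 equiv), MeOH, 0 °C to rt; aq. HCl work-up
Reagents that add atoms: methyl iodide, CI
Why: Exhaustive C-methylation of the resorcinol-type dianion (alkylative dearomatization, the classical phloroglucinol C-methylation) should put one methyl on each free ring carbon and a second on one of them and then stop, because the ester-bearing carbon is deactivated and the O-methylated carbon cannot become a carbonyl, which places the methoxy group between C–Me and CMe2 without a regiochemical choice.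

Step 4
Reactants: 4 benzyl 2-hydroxy-4-methoxy-3,5,5-trimethyl-6-oxocyclohexa-1,3-diene-1-carboxylate
Product: 6 5-methoxy-4,6,6-trimethylcyclohex-4-ene-1,3-dione, via beta-keto acid 5 (not isolated)
Conditions: H2 (1 atm), 10% Pd/C, EtOAc, rt; then 40 °C
Reagents that add atoms: none
Why: Hydrogenolysis of the benzyl ester should give a 2-carboxy-1,3-dione that loses CO2 spontaneously (decarboxylation of a beta-keto acid) under neutral conditions that spare the acid-labile vinylogous methyl ester.

Step 5
Reactants: 7 prop-2-yn-1-ol; 8 5-bromo-2-methylpent-2-ene
Product: 11 (Z)-2-(iodomethylidene)-6-methylhept-5-en-1-ol, via homoprenylmagnesium bromide 9 (not isolated), via alkenylmagnesium alkoxide 10 (not isolated)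
Conditions: 8, Mg, THF; then 7, CuI (10 mol %), THF, -10 °C to rt (2.5 equiv of 9); then I2, -78 to 0 °C; H2O work-up
Reagents that add atoms: iodine, II
Why: Copper-catalysed anti-carbomagnesiation of the magnesium alkoxide of propargyl alcohol should deliver the alkyl group to C2 and a chelated alkenylmagnesium at C3 cis to the CH2O group, and iodinolysis with retention fixes the (Z) geometry.

Step 6
Reactants: 11 (Z)-2-(iodomethylidene)-6-methylhept-5-en-1-ol
Product: 12 (Z)-1-bromo-2-(iodomethylidene)-6-methylhept-5-ene
Conditions: CBr4, PPh3, CH2Cl2, 0 °C
Reagents that add atoms: carbon tetrabromide, BrC(Br)(Br)Br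
Why: The Appel reaction should convert the primary allylic alcohol into the bromide by SN2 displacement under neutral conditions that leave the alkenyl iodide and the trisubstituted alkene untouched.

Step 7
Reactants: 6 5-methoxy-4,6,6-trimethylcyclohex-4-ene-1,3-dione; 12 (Z)-1-bromo-2-(iodomethylidene)-6-methylhept-5-ene
Product: 13 2-[(2Z)-2-(iodomethylidene)-6-methylhept-5-en-1-yl]-5-methoxy-4,6,6-trimethylcyclohex-4-ene-1,3-dione
Conditions: 6 (1.5 equiv), K2CO3, H2O/THF, rt
Reagents that add atoms: none
Why: SN2 C-alkylation of the soft enolate of the cyclic 1,3-dione by a primary allylic bromide is favoured in a protic medium over O-alkylation, excess 6 should suppress a second alkylation, and the new stereocentre at C2 is enolizable and of no consequence.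

Step 8
Reactants: 13 2-[(2Z)-2-(iodomethylidene)-6-methylhept-5-en-1-yl]-5-methoxy-4,6,6-trimethylcyclohex-4-ene-1,3-dione; 14 isoprene
Product: 15 (6R,11S)-3-methoxy-2,4,4-trimethyl-8-(4-methylpent-3-en-1-yl)-11-(prop-1-en-2-yl)spiro[5.5]undeca-2,8-diene-1,5-dione
Conditions: Pd2(dba)3 (2.5 mol %), (S)-t-Bu-PHOX (6 mol %), K2CO3 (2 equiv), 14 (5 equiv), DMF, 60 °C, sealed tube
Reagents that add atoms: none
Why: Oxidative addition of zerovalent palladium into the C–I bond of 13 with retention of the (Z) geometry is followed by syn carbopalladation of the unsubstituted vinyl terminus of isoprene (bond C9–C10), and the resulting η3-allyl palladium complex is attacked at its proximal terminus, anti to palladium, by the tethered potassium enolate of the ring-A dione (bond C11–C6), which releases zerovalent palladium; the closest known reaction type is the palladium-catalysed carboannulation of 1,3-dienes by alkenyl halides that carry a stabilized carbon nucleophile, run here as an enantioselective Heck/Tsuji–Trost cascade. Ring B closes in a 6-exo mode with respect to the allyl unit (the isopropenyl C=C stays outside the ring), which is preferred over attack at the distal CH2 terminus and over O-attack, both of which would give eight-membered rings. C11 is controlled by the chiral P,N ligand: the two faces of the allyl complex interconvert by η3–η1–η3 slippage through the unsubstituted CH2 terminus, so the ligand should select the diastereomeric complex that is alkylated faster. C6 is controlled relative to C11 by the chair-like closure, in which the isopropenyl-bearing terminus should sit pseudo-axial next to the forming quaternary centre and anti to the bulkier C(=O)–CMe2 arm of the planar enolate, so that it ends cis to the C1 carbonyl as in the target. The step needs carbopalladation at the less substituted diene terminus (secured by sterics), C- over O-capture (secured by ring size) and cyclization faster than beta-hydride elimination of the allyl complex (secured by the intramolecular soft enolate).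

Step 9
Reactants: 15 (6R,11S)-3-methoxy-2,4,4-trimethyl-8-(4-methylpent-3-en-1-yl)-11-(prop-1-en-2-yl)spiro[5.5]undeca-2,8-diene-1,5-dione
Product: 16 (6R,11S)-3-methoxy-2,4,4-trimethyl-8-(4-methylpent-3-en-1-yl)-11-(propan-2-yl)spiro[5.5]undeca-2,8-diene-1,5-dione
Conditions: H2 (1 atm), RhCl(PPh3)3 (5 mol %), benzene/EtOH, rt
Reagents that add atoms: none
Why: Homogeneous hydrogenation with RhCl(PPh3)3 should reduce the 1,1-disubstituted alkene much faster than the two trisubstituted alkenes and the tetrasubstituted enol ether, and no stereocentre is touched.

Compound list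
1 | 2,4,6-trihydroxybenzoic acid | OC(=O)c1c(O)cc(O)cc1O | starting material
2 | benzyl 2,4,6-trihydroxybenzoate | O=C(OCc1ccccc1)c1c(O)cc(O)cc1O | intermediate
3 | benzyl 2,6-dihydroxy-4-methoxybenzoate | COc1cc(O)c(C(=O)OCc2ccccc2)c(O)c1 | intermediate
4 | benzyl 2-hydroxy-4-methoxy-3,5,5-trimethyl-6-oxocyclohexa-1,3-diene-1-carboxylate | COC1=C(C)C(O)=C(C(=O)OCc2ccccc2)C(=O)C1(C)C | intermediate
5 | 2-hydroxy-4-methoxy-3,5,5-trimethyl-6-oxocyclohexa-1,3-diene-1-carboxylic acid (beta-keto acid, not isolated) | COC1=C(C)C(O)=C(C(O)=O)C(=O)C1(C)C | intermediate
6 | 5-methoxy-4,6,6-trimethylcyclohex-4-ene-1,3-dione (largely enolized) | COC1=C(C)C(=O)CC(=O)C1(C)C | intermediate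
7 | prop-2-yn-1-ol | OCC#C | starting material
8 | 5-bromo-2-methylpent-2-ene | CC(C)=CCCBr | starting material
9 | (4-methylpent-3-en-1-yl)magnesium bromide (not isolated) | CC(C)=CCC[Mg]Br | intermediate
10 | bromomagnesium (Z)-2-[(bromomagnesio)methylidene]-6-methylhept-5-en-1-olate, Mg on the alkene carbon cis to CH2O (not isolated) | CC(C)=CCC/C(CO[Mg]Br)=C/[Mg]Br | intermediate
11 | (Z)-2-(iodomethylidene)-6-methylhept-5-en-1-ol | CC(C)=CCC/C(CO)=C/I | intermediate
12 | (Z)-1-bromo-2-(iodomethylidene)-6-methylhept-5-ene | CC(C)=CCC/C(CBr)=C/I | intermediate
13 | 2-[(2Z)-2-(iodomethylidene)-6-methylhept-5-en-1-yl]-5-methoxy-4,6,6-trimethylcyclohex-4-ene-1,3-dione | COC1=C(C)C(=O)C(C/C(CCC=C(C)C)=C\I)C(=O)C1(C)C | intermediate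
14 | isoprene (2-methylbuta-1,3-diene) | C=CC(C)=C | starting material
15 | (6R,11S)-3-methoxy-2,4,4-trimethyl-8-(4-methylpent-3-en-1-yl)-11-(prop-1-en-2-yl)spiro[5.5]undeca-2,8-diene-1,5-dione | COC1=C(C)C(=O)[C@]2(CC(CCC=C(C)C)=CC[C@H]2C(C)=C)C(=O)C1(C)C | intermediate
16 | (6R,11S)-3-methoxy-2,4,4-trimethyl-8-(4-methylpent-3-en-1-yl)-11-(propan-2-yl)spiro[5.5]undeca-2,8-diene-1,5-dione (CNP0419264.1) | COC1=C(C)C(=O)[C@]2(CC(CCC=C(C)C)=CC[C@H]2C(C)C)C(=O)C1(C)C | target

Total step count: 9. Longest linear sequence: 7 steps (1 to 2 to 3 to 4 to 6 to 13 to 15 to 16).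

Steps most likely to fail

Step 8. What may go wrong: insufficient facial discrimination at the allyl complex (enantioselectivity) or at the enolate (relative configuration of C6 and C11) when one ligand must serve both the Heck event and the allylic alkylation, and diversion of the organopalladium intermediates into O-vinylation or beta-hydride elimination. The fallback sets out from 13 and comes back at 15; it gives up the single-operation annulation in exchange for two separately tunable known reactions. Compound 13 is coupled with 2-methyl-2-vinyloxirane under Pd(OAc)2, HCO2Na and Bu4NCl in DMF (alkenyl halide/vinyl epoxide coupling with beta-alkoxide elimination), which should give the skipped dienyl alcohol 2-[(2Z,5E)-7-hydroxy-6-methyl-2-(4-methylpent-3-en-1-yl)hepta-2,5-dien-1-yl]-5-methoxy-4,6,6-trimethylcyclohex-4-ene-1,3-dione F1. F1 is then cyclized by an intramolecular asymmetric Tsuji–Trost alkylation, in which the acidic dione activates the allylic alcohol (Pd2(dba)3, the C2-symmetric bis(2-diphenylphosphinobenzamide) of trans-1,2-diaminocyclohexane, CH2Cl2, rt), to 15 through the same allyl complex.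

Step 7. What may go wrong: O-alkylation of the ambident enolate and a second alkylation of the product. The fallback sets out from the magnesium intermediate 10 and from 6 and comes back at 15. Intermediate 10 is quenched with N-bromosuccinimide in place of iodine to give (Z)-2-(bromomethylidene)-6-methylhept-5-en-1-ol F2, and methyl chloroformate with pyridine gives (Z)-2-(bromomethylidene)-6-methylhept-5-en-1-yl methyl carbonate F3. Pd(PPh3)4 in THF at rt should ionize the allylic carbonate while the alkenyl bromide stays inert, and 6 is C-allylated at the unsubstituted allyl terminus (Tsuji–Trost reaction, in which O-allyl products re-ionize and funnel to carbon) to give 2-[(2Z)-2-(bromomethylidene)-6-methylhept-5-en-1-yl]-5-methoxy-4,6,6-trimethylcyclohex-4-ene-1,3-dione F4. Retention of the (Z) geometry through the allyl complex would need to be confirmed. The annulation of step 8, run at 80 °C for the alkenyl bromide, returns to 15.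

Step 3. What may go wrong: stalling of the third, dearomatizing C-methylation because only two phenoxides activate the ring, competing O-methylation of the phenols and ester exchange by methoxide. The fallback sets out from 2 and comes back at 4. The triol 2 is C-methylated three times first (MeI 3 equiv, NaOMe, MeOH; the classical trimethylation of an acylphloroglucinol trianion) to give benzyl 2,4-dihydroxy-3,5,5-trimethyl-6-oxocyclohexa-1,3-diene-1-carboxylate F5. Its only enol hydroxyl that is not chelated to the ester, the one between C–Me and CMe2, is then O-methylated with trimethylsilyldiazomethane in MeOH/toluene to give 4.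

Further compounds
F1 | step 8 | 2-[(2Z,5E)-7-hydroxy-6-methyl-2-(4-methylpent-3-en-1-yl)hepta-2,5-dien-1-yl]-5-methoxy-4,6,6-trimethylcyclohex-4-ene-1,3-dione | COC1=C(C)C(=O)C(C/C(CCC=C(C)C)=C\C/C=C(\C)CO)C(=O)C1(C)C
F2 | step 7 | (Z)-2-(bromomethylidene)-6-methylhept-5-en-1-ol | CC(C)=CCC/C(CO)=C/Br
F3 | step 7 | (Z)-2-(bromomethylidene)-6-methylhept-5-en-1-yl methyl carbonate | CC(C)=CCC/C(COC(=O)OC)=C/Br
F4 | step 7 | 2-[(2Z)-2-(bromomethylidene)-6-methylhept-5-en-1-yl]-5-methoxy-4,6,6-trimethylcyclohex-4-ene-1,3-dione | COC1=C(C)C(=O)C(C/C(CCC=C(C)C)=C\Br)C(=O)C1(C)C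
F5 | step 3 | benzyl 2,4-dihydroxy-3,5,5-trimethyl-6-oxocyclohexa-1,3-diene-1-carboxylate | O=C(OCc1ccccc1)C1=C(O)C(C)=C(O)C(C)(C)C1=O
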